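**Retrosynthetic overview**

1. Ring A endgame: the acetate comes from the C1 alcohol; the trans C3-chloro/C4-bromo pair from titanium-alkoxide-directed addition of Br and Cl across a C3=C4 alkene; the C1 carbinol and that alkene from deconjugative reduction of a ring A enone.
2. C11(Me)OH comes from a C11 ketone by methylenation, epoxidation from the equatorial face and hydride opening.
3. Key disconnection: ring B at C8–C9, by 6-endo cyclization of an α-bromoalkyl radical at C8 (from a neopentylic CHBr2 group) onto a C11 acryloyl group; both carbons are electrophilic in the precursor (gem-dibromide carbon, enone β-carbon) and are joined through a radical.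
4. Enabling feature: with C11 held at the ketone level, C10=C9 is an enone whose carbonyl lies inside the forming ring B, and only the quaternary carbons C7 (gem-dimethyl) and C6 (spiro centre) separate the radical carbon from it, so 6-endo closure is electronically favoured and conformationally assisted.
5. The C6–C7 bond (two quaternary carbons) and the C6 stereocentre come from a Claisen rearrangement of the O-prenyl enol ether of 6-formyl-3-methylcyclohex-2-enone; ring order: ring A (bought as 3-methylcyclohex-2-en-1-one) first, ring B in step 8.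

Key step: step 8

Remark (labels): C1–C11 in the text are the target's spiro[5.5]undecane locants (ring A = C1–C6, C1 bears the acetate; ring B = C6–C11, C7 = CMe2, C8 = CHBr, C11 = C(Me)OH), whatever the numbering in the names of intermediates.

Remark (assumption): enol ether 4 is taken to be the E isomer and in step 3 whichever catalyst antipode gives (S)-5 is used.

**Route**

Step 1
Reactants: 1 3-methylcyclohex-2-en-1-one
Product: 2 (6Z)-6-(hydroxymethylidene)-3-methylcyclohex-2-en-1-one
Conditions: LiN(i-Pr)2, THF, −78 °C; HCO2Et, −78 to 0 °C; 1 M HCl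
Reagents that add atoms: ethyl formate, CCOC=O
Why: Claisen-type C-formylation of the kinetic α′-enolate, formed at the only non-vinylogous α-position (the future spiro carbon C6), should give the chelated hydroxymethylidene ketone, which stays as its stable enolate until acidification; no stereocentre is formed.

Step 2
Reactants: 2 (6Z)-6-(hydroxymethylidene)-3-methylcyclohex-2-en-1-one; 3 3-methylbut-2-en-1-ol
Product: 4 (6E)-3-methyl-6-{[(3-methylbut-2-en-1-yl)oxy]methylidene}cyclohex-2-en-1-one
Conditions: PPh3, DIAD, THF, 0 °C to rt
Reagents that add atoms: none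
Why: Mitsunobu O-alkylation of the acidic enol by the activated primary allylic alcohol in an SN2 sense should give the allyl vinyl ether at the exocyclic oxygen without C-prenylation; no stereocentre is formed.

Step 3
Reactants: 4 (6E)-3-methyl-6-{[(3-methylbut-2-en-1-yl)oxy]methylidene}cyclohex-2-en-1-one
Product: 5 (1S)-4-methyl-1-(2-methylbut-3-en-2-yl)-2-oxocyclohex-3-ene-1-carbaldehyde
Conditions: chiral N,N′-bis[trans-2-(2-arylpyrrol-1-yl)cyclohexyl]guanidinium B[3,5-(CF3)2C6H3]4 (20 mol %, enantiomer chosen for the configuration of 5), hexanes, 40 °C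
Reagents that add atoms: none
Why: Proposed new method: the [3,3]-sigmatropic (Claisen) rearrangement delivers the tertiary prenyl terminus to C6, forming the C6–C7 bond between two quaternary carbons and releasing the C11 aldehyde; the chiral guanidinium is proposed to hydrogen-bond to the ring carbonyl oxygen, where negative charge builds up in the dipolar transition state (dicarbonyl-enolate/allyl-cation character), while its aryl groups stabilise the prenyl fragment and so differentiate the two faces of C6; the closest known reaction type is the guanidinium-catalysed enantioselective Claisen rearrangement of O-allyl enol ethers of cyclic β-keto esters, which forms quaternary centres in the same way.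

Step 4
Reactants: 5 (1S)-4-methyl-1-(2-methylbut-3-en-2-yl)-2-oxocyclohex-3-ene-1-carbaldehyde
Product: 6 (6S)-6-(1-hydroxyprop-2-en-1-yl)-3-methyl-6-(2-methylbut-3-en-2-yl)cyclohex-2-en-1-one (both carbinol epimers)
Conditions: CH2=CHMgBr, THF, −78 °C; 1 M HCl, −78 °C
Reagents that add atoms: vinylmagnesium bromide, C=C[Mg]Br
Why: Grignard 1,2-addition should take place only at the aldehyde, far more electrophilic than the hindered conjugated ring ketone, and the cold quench avoids retro-aldol loss of the new side chain; the carbinol centre is uncontrolled and is removed in step 5.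

Step 5
Reactants: 6 (6S)-6-(1-hydroxyprop-2-en-1-yl)-3-methyl-6-(2-methylbut-3-en-2-yl)cyclohex-2-en-1-one
Product: 7 (6S)-3-methyl-6-(2-methylbut-3-en-2-yl)-6-(prop-2-enoyl)cyclohex-2-en-1-one
Conditions: Dess–Martin periodinane, CH2Cl2, 0 °C to rt
Reagents that add atoms: none
Why: Dess–Martin oxidation of the secondary allylic alcohol under neutral conditions should convert both epimers into the same vinyl ketone, which sets up C10=C9 as the radical acceptor.

Step 6
Reactants: 7 (6S)-3-methyl-6-(2-methylbut-3-en-2-yl)-6-(prop-2-enoyl)cyclohex-2-en-1-one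
Product: 9 2-methyl-2-[(1S)-4-methyl-2-oxo-1-(prop-2-enoyl)cyclohex-3-en-1-yl]propanal, via ozonide 8 (not isolated)
Conditions: O3, CH2Cl2, −78 °C (Sudan red 7B end point); Me2S, −78 °C to rt
Reagents that add atoms: ozone, [O-][O+]=O
Why: Ozonolysis should cleave only the isolated monosubstituted alkene, which reacts with the electrophilic oxidant much faster than the two electron-poor enone double bonds, and reductive work-up gives the neopentylic C8 aldehyde.

Step 7
Reactants: 9 2-methyl-2-[(1S)-4-methyl-2-oxo-1-(prop-2-enoyl)cyclohex-3-en-1-yl]propanal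
Product: 10 (6S)-6-(1,1-dibromo-2-methylpropan-2-yl)-3-methyl-6-(prop-2-enoyl)cyclohex-2-en-1-one
Conditions: (PhO)3P, Br2, CH2Cl2, −78 °C to rt
Reagents that add atoms: bromine, BrBr
Why: Deoxygenative gem-dibromination of a non-enolisable aldehyde by the phosphite–bromine adduct (Appel-type activation of the carbonyl oxygen, then two bromide deliveries) is expected to spare the two ketones, which need base and heat to react with this reagent.

Step 8
Reactants: 10 (6S)-6-(1,1-dibromo-2-methylpropan-2-yl)-3-methyl-6-(prop-2-enoyl)cyclohex-2-en-1-one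
Product: 13 (6S,10R)-10-bromo-3,11,11-trimethylspiro[5.5]undec-2-ene-1,7-dione, via α-bromoalkyl radical 11 (not isolated), via α-keto radical 12 (not isolated)
Conditions: Bu3SnH (1.1 equiv, syringe pump), AIBN (10 mol %), benzene (5 mM), 80 °C
Reagents that add atoms: none
Why: The tributyltin radical abstracts one bromine of the neopentylic CHBr2 group to give the C8 radical 11, which adds to the terminal acryloyl carbon C9 to give the α-keto radical 12 at C10; this takes hydrogen from Bu3SnH and carries the chain. The closest known reaction type is the tin-hydride-mediated 6-endo cyclization of alkyl radicals onto vinyl ketones whose carbonyl lies inside the forming ring, combined with the known cyclizations of α-haloalkyl radicals generated from gem-dihalides. Ring B closes in the 6-endo-trig mode, because attack at C9 gives a delocalised α-keto radical, whereas 5-exo attack at C10 would give a primary radical and a cyclopentane with three contiguous quaternary carbons. The only new stereocentre, C8, should be set in a chair-like transition state with bromine pseudo-equatorial and the ring A carbonyl carbon C1 pseudo-axial on the forming ring (C1 is smaller than C5H2 and its dipole is turned away from the C11 carbonyl), which corresponds to (8R). The step needs selective abstraction from CHBr2 over the product monobromide (weaker C–Br bond, limiting stannane added slowly), cyclization faster than hydrogen transfer (high dilution, Thorpe–Ingold effect of C7 and C6) and discrimination against the ring A enone, whose β-carbon C3 is disubstituted and would lead to a bicyclo[2.2.2]octane with a new quaternary centre.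

Step 9
Reactants: 13 (6S,10R)-10-bromo-3,11,11-trimethylspiro[5.5]undec-2-ene-1,7-dione
Product: 14 (6R,10R)-10-bromo-3,11,11-trimethyl-7-methylidenespiro[5.5]undec-2-en-1-one
Conditions: Cp2Ti(μ-Cl)(μ-CH2)AlMe2, THF–toluene, −40 to 0 °C
Reagents that add atoms: Tebbe reagent Cp2Ti(μ-Cl)(μ-CH2)AlMe2, C[Al-]1(C)C[Ti](C2C=CC=C2)(C2C=CC=C2)[Cl+]1
Why: Tebbe olefination with the non-basic titanium methylidene should methylenate the saturated, more electrophilic C11 ketone in preference to the vinylogously deactivated ring A enone carbonyl and without elimination of the secondary bromide.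

Step 10
Reactants: 14 (6R,10R)-10-bromo-3,11,11-trimethyl-7-methylidenespiro[5.5]undec-2-en-1-one
Product: 15 (6S,7R,10R)-10-bromo-3,11,11-trimethyl-1-oxospiro[5.5]undec-2-ene-7-spiro-2′-oxirane (oxirane O equatorial on ring B and syn to C1)
Conditions: dimethyldioxirane, acetone, 0 °C
Reagents that add atoms: dimethyldioxirane, CC1(C)OO1
Why: Dioxirane epoxidation (concerted oxygen transfer, neutral) should touch only the electron-rich 1,1-disubstituted alkene and attack its equatorial face, because the axial face is shielded 1,3-diaxially by the axial methyl group on C7; this places the oxygen on C11 syn to C1 as required.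

Step 11
Reactants: 15 (6S,7R,10R)-10-bromo-3,11,11-trimethyl-1-oxospiro[5.5]undec-2-ene-7-spiro-2′-oxirane
Product: 18 (1R,6R,7R,10R)-10-bromo-3,11,11-trimethyl-7-spiro-2′-oxiranylspiro[5.5]undec-3-en-1-ol, via potassium dienolate 16 (not isolated), via β,γ-unsaturated ketone 17 (not isolated)
Conditions: KOt-Bu, t-BuOH–THF, 0 °C; AcOH, −78 °C; NaBH4, MeOH, −78 to −20 °C
Reagents that add atoms: none
Why: Deconjugative reduction: the thermodynamic endocyclic dienolate is protonated kinetically at C2 to give the C3=C4 ketone, which borohydride reduces before reconjugation, and hydride should add axially, anti to the pseudo-axial C6–C11 bond (the bulkier C7 is equatorial on ring A), so that the C1 hydroxyl is cis to C11.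

Step 12
Reactants: 18 (1R,6R,7R,10R)-10-bromo-3,11,11-trimethyl-7-spiro-2′-oxiranylspiro[5.5]undec-3-en-1-ol
Product: 19 (1R,6R,7R,10R)-10-bromo-3,7,11,11-tetramethylspiro[5.5]undec-3-ene-1,7-diol
Conditions: LiAlH4, THF, 0 °C; then H2O
Reagents that add atoms: none
Why: SN2 hydride opening of the 1,1-disubstituted epoxide at its CH2 carbon should give the tertiary alcohol with the C11 configuration fixed in step 10, while the neopentylic secondary bromide at C8 is inert to hydride substitution.

Step 13
Reactants: 19 (1R,6R,7R,10R)-10-bromo-3,7,11,11-tetramethylspiro[5.5]undec-3-ene-1,7-diol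
Product: 20 (1R,3S,4S,6R,7R,10R)-4,10-dibromo-3-chloro-3,7,11,11-tetramethylspiro[5.5]undecane-1,7-diol
Conditions: NBS, ClTi(Oi-Pr)3, CH2Cl2–hexanes, −20 °C
Reagents that add atoms: N-bromosuccinimide, O=C1CCC(=O)N1Br; chlorotitanium triisopropoxide, CC(C)O[Ti](Cl)(OC(C)C)OC(C)C
Why: Alkoxide-directed bromochlorination, known for allylic and homoallylic alcohols: the syn-1,3-diol should bind titanium as a chelate on the lower face, the alkene takes bromonium from NBS on the opposite face, and chloride is delivered from titanium to the tertiary (Markovnikov) carbon C3 on the face of the C1 oxygen, which gives the trans C3-chloro/C4-bromo pair with chlorine cis to the C1 oxygen.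

Step 14
Reactants: 20 (1R,3S,4S,6R,7R,10R)-4,10-dibromo-3-chloro-3,7,11,11-tetramethylspiro[5.5]undecane-1,7-diol
Product: 21 (1R,3S,4S,6R,8R,11R)-4,8-dibromo-3-chloro-11-hydroxy-3,7,7,11-tetramethylspiro[5.5]undecan-1-yl acetate
Conditions: Ac2O, pyridine, DMAP (cat.), CH2Cl2, 0 °C to rt
Reagents that add atoms: acetic anhydride, CC(=O)OC(C)=O
Why: DMAP-catalysed acylation should esterify only the secondary C1 hydroxyl, because the tertiary C11 hydroxyl flanked by two quaternary carbons is not acylated under these conditions.

**Compound list**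

1 | 3-methylcyclohex-2-en-1-one | CC1=CC(=O)CCC1 | starting material
2 | (6Z)-6-(hydroxymethylidene)-3-methylcyclohex-2-en-1-one | O/C=C1/CCC(C)=CC1=O | intermediate
3 | 3-methylbut-2-en-1-ol | CC(C)=CCO | starting material
4 | (6E)-3-methyl-6-{[(3-methylbut-2-en-1-yl)oxy]methylidene}cyclohex-2-en-1-one | CC(C)=CCO/C=C1\CCC(C)=CC1=O | intermediate
5 | (1S)-4-methyl-1-(2-methylbut-3-en-2-yl)-2-oxocyclohex-3-ene-1-carbaldehyde | O=C1C=C(C)CC[C@@]1(C=O)C(C)(C)C=C | intermediate
6 | (6S)-6-(1-hydroxyprop-2-en-1-yl)-3-methyl-6-(2-methylbut-3-en-2-yl)cyclohex-2-en-1-one, both carbinol epimers | O=C1C=C(C)CC[C@@]1(C(O)C=C)C(C)(C)C=C | intermediate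
7 | (6S)-3-methyl-6-(2-methylbut-3-en-2-yl)-6-(prop-2-enoyl)cyclohex-2-en-1-one | O=C1C=C(C)CC[C@@]1(C(=O)C=C)C(C)(C)C=C | intermediate
8 | ozonide: (6S)-3-methyl-6-(prop-2-enoyl)-6-[2-(1,2,4-trioxolan-3-yl)propan-2-yl]cyclohex-2-en-1-one | O=C1C=C(C)CC[C@@]1(C(=O)C=C)C(C)(C)C2OCOO2 | intermediate
9 | 2-methyl-2-[(1S)-4-methyl-2-oxo-1-(prop-2-enoyl)cyclohex-3-en-1-yl]propanal | O=C1C=C(C)CC[C@@]1(C(=O)C=C)C(C)(C)C=O | intermediate
10 | (6S)-6-(1,1-dibromo-2-methylpropan-2-yl)-3-methyl-6-(prop-2-enoyl)cyclohex-2-en-1-one | O=C1C=C(C)CC[C@@]1(C(=O)C=C)C(C)(C)C(Br)Br | intermediate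
11 | α-bromoalkyl radical at C8 derived from 10 | O=C1C=C(C)CC[C@@]1(C(=O)C=C)C(C)(C)[CH]Br | intermediate
12 | cyclized α-keto radical at C10 | O=C1C=C(C)CC[C@@]12C(C)(C)[C@H](Br)C[CH]C2=O | intermediate
13 | (6S,10R)-10-bromo-3,11,11-trimethylspiro[5.5]undec-2-ene-1,7-dione | O=C1C=C(C)CC[C@@]12C(C)(C)[C@H](Br)CCC2=O | intermediate
14 | (6R,10R)-10-bromo-3,11,11-trimethyl-7-methylidenespiro[5.5]undec-2-en-1-one | O=C1C=C(C)CC[C@@]12C(C)(C)[C@H](Br)CCC2=C | intermediate
15 | (6S,7R,10R)-10-bromo-3,11,11-trimethyl-1-oxospiro[5.5]undec-2-ene-7-spiro-2′-oxirane | O=C1C=C(C)CC[C@@]12C(C)(C)[C@H](Br)CC[C@@]23OC3 | intermediate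
16 | potassium dienolate of 15 (C1–O−, C1=C2, C3=C4) | [K+].[O-]C1=CC(C)=CC[C@@]12C(C)(C)[C@H](Br)CC[C@@]23OC3 | intermediate
17 | (6S,7R,10R)-β,γ-unsaturated ketone, the C3=C4 isomer of 15 | O=C1CC(C)=CC[C@@]12C(C)(C)[C@H](Br)CC[C@@]23OC3 | intermediate
18 | (1R,6R,7R,10R)-10-bromo-3,11,11-trimethyl-7-spiro-2′-oxiranylspiro[5.5]undec-3-en-1-ol | O[C@@H]1CC(C)=CC[C@@]12C(C)(C)[C@H](Br)CC[C@@]23OC3 | intermediate
19 | (1R,6R,7R,10R)-10-bromo-3,7,11,11-tetramethylspiro[5.5]undec-3-ene-1,7-diol | O[C@@H]1CC(C)=CC[C@@]12C(C)(C)[C@H](Br)CC[C@@]2(C)O | intermediate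
20 | (1R,3S,4S,6R,7R,10R)-4,10-dibromo-3-chloro-3,7,11,11-tetramethylspiro[5.5]undecane-1,7-diol | O[C@@H]1C[C@](C)(Cl)[C@@H](Br)C[C@@]12C(C)(C)[C@H](Br)CC[C@@]2(C)O | intermediate
21 | (1R,3S,4S,6R,8R,11R)-4,8-dibromo-3-chloro-11-hydroxy-3,7,7,11-tetramethylspiro[5.5]undecan-1-yl acetate | CC(=O)O[C@@H]1C[C@](C)(Cl)[C@@H](Br)C[C@@]12C(C)(C)[C@H](Br)CC[C@@]2(C)O | target

**Totals and risks**

Total step count: 14. Longest linear sequence: 14 steps (from compound 1).

Steps most likely to fail:

1. Step 3 (carries the label "Proposed new method:"). The E enol ether offers the catalyst only one binding point, so enantiofacial discrimination may be poor. The hydrogen-bond donor may also ionise the prenyl ether, leading to a 1,3-shift (linear C-prenylation) or loss of isoprene. The fallback uses known chemistry and moves the stereocontrol into the allyl fragment. It sets out from compound 2 and comes back to the route at compound 9. Commercial 4-methylpent-3-en-2-one is reduced by CBS reduction ((S)-2-methyl-CBS-oxazaborolidine, BH3·SMe2) to (R)-4-methylpent-3-en-2-ol F1. Mitsunobu coupling of F1 with 2 (PPh3, DIAD) proceeds with inversion to the (S)-configured E enol ether F2. Thermal Claisen rearrangement (toluene, 110 °C) through the chair transition state with the methyl group equatorial should transfer the carbinol chirality to C6 and give the (1S)-aldehyde F3, which carries an (E)-propenyl group in place of vinyl. Vinylmagnesium bromide and then Dess–Martin periodinane, as in steps 4 and 5, give carbinol F4 and enone F5. Ozonolysis as in step 6 cleaves the propenyl double bond, the most electron-rich one, to aldehyde 9.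

2. Step 8 (key step). The C8 radical may take hydrogen before it cyclizes, may add to the ring A enone, or may close through the chair with the other ring A carbon axial (C8 epimer); the product monobromide may also be reduced further. The fallback removes the hydride donor and changes the chain to atom transfer. It sets out from compound 10 and comes back at compound 13. Copper-catalysed atom-transfer radical cyclization (CuBr, tris(2-pyridylmethyl)amine, catalytic AIBN, toluene, 60 °C) should give the C10-bromo spiro dione F6 with bromine transferred to the α-keto radical. Zinc dust in AcOH then removes only the activated α-keto bromine to give 13.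

3. Step 13. Facial or positional control of the Br/Cl addition may be incomplete, and the C11 hydroxyl may capture the bromonium ion across ring A as an ether. The fallback introduces the two halogens one after the other by substitution chemistry. It sets out from compound 19 and comes back at compound 21. Hydroxyl-directed epoxidation (VO(acac)2, t-BuOOH) gives the C3–C4 epoxide cis to the C1 hydroxyl, epoxy diol F7. Bromide opening at the less substituted C4 with inversion (Li2NiBr4, THF) gives the 4-bromo-3-hydroxy triol F8. Selective acetylation of the secondary hydroxyl (Ac2O, pyridine) gives acetate F9. HCl in CH2Cl2 at 0 °C then replaces the tertiary C3 hydroxyl by chloride with retention through the bromonium ion formed by the anti bromine, which gives 21.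

**Further compounds**

F1 | step 3 | (R)-4-methylpent-3-en-2-ol | CC(C)=C[C@@H](C)O
F2 | step 3 | (6E)-3-methyl-6-({[(2S)-4-methylpent-3-en-2-yl]oxy}methylidene)cyclohex-2-en-1-one | CC(C)=C[C@H](C)O/C=C1\CCC(C)=CC1=O
F3 | step 3 | (1S)-4-methyl-1-[(3E)-2-methylpent-3-en-2-yl]-2-oxocyclohex-3-ene-1-carbaldehyde | O=C1C=C(C)CC[C@@]1(C=O)C(C)(C)/C=C/C
F4 | step 3 | (6S)-6-(1-hydroxyprop-2-en-1-yl)-3-methyl-6-[(3E)-2-methylpent-3-en-2-yl]cyclohex-2-en-1-one, both carbinol epimers | O=C1C=C(C)CC[C@@]1(C(O)C=C)C(C)(C)/C=C/C
F5 | step 3 | (6S)-3-methyl-6-[(3E)-2-methylpent-3-en-2-yl]-6-(prop-2-enoyl)cyclohex-2-en-1-one | O=C1C=C(C)CC[C@@]1(C(=O)C=C)C(C)(C)/C=C/C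
F6 | step 8 | C10-bromo derivative of 13 (target numbering), both C10 epimers | O=C1C=C(C)CC[C@@]12C(C)(C)[C@H](Br)CC(Br)C2=O
F7 | step 13 | C3–C4 epoxide of 19, oxirane oxygen cis to the C1 hydroxyl | O[C@@H]1C[C@]2(C)O[C@@H]2C[C@@]13C(C)(C)[C@H](Br)CC[C@@]3(C)O
F8 | step 13 | 4,10-dibromo-3,7,11,11-tetramethylspiro[5.5]undecane-1,3,7-triol, C4 bromine trans to the C3 hydroxyl | O[C@@H]1C[C@](C)(O)[C@@H](Br)C[C@@]12C(C)(C)[C@H](Br)CC[C@@]2(C)O
F9 | step 13 | C1 acetate of F8 | CC(=O)O[C@@H]1C[C@](C)(O)[C@@H](Br)C[C@@]12C(C)(C)[C@H](Br)CC[C@@]2(C)O
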